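The numbers of this flask belong to no real substance; the run is a simulation.

If every batch of target in a flask is followed by its age, the share asked for becomes an average over ages, and each set-up is a different spread of ages.

all flasks: free catalyst 0.64 mM; impurity 92 µM
- cedar: substrate 0.10 M (fed, over 64.0 s); time 80 s; all but substrate at the start; substrate goes in evenly over 64.0 s, the run ends at 80 s
- maple: substrate 0.10 M; one stirred flow tank at steady state, fed with the mixture as stated, mean residence time 80 s
- elm: substrate 0.10 M; time 80 s; a closed flask charged with all of it at once and left for 80 s

1. the set-up with the highest share of target in all that became target or isomer of the product, at the outlet or at the end ("none" if the first two lie within 2 percentage points) (cedar / maple / elm / none)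
2. share of target in all that became target or isomer of the product, at the outlet or at the end, cedar
3. share of target in all that became target or isomer of the product, at the outlet or at the end, maple
4. share of target in all that became target or isomer of the product, at the outlet or at the end, elm

- in percentages every species weighs as the substrate in it: one homo dimer counts as two
- a doubled species enters its step squared and goes two at a time
- the stated concentrations are those of everything mixed, before any reaction; amounts are the same in each set-up
- the feed brings no volume worth counting
- run time (cedar): 80 s

    target + free catalyst ⇌ isomer of the product + free catalyst, rate k1*[free catalyst]*[target] forward; the back reaction follows from the equilibrium constant (K1 = 0.10, k1 = 6.7 M⁻¹ s⁻¹)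
    substrate + free catalyst ⇌ target + free catalyst, rate k2*[substrate]*[free catalyst] forward; the back reaction follows from the equilibrium constant (K2 = 1.9, k2 = 14 M⁻¹ s⁻¹)
    substrate + free catalyst → spent catalyst A (k3 = 0.041 M⁻¹ s⁻¹)
    free catalyst + impurity → spent catalyst B (k4 = 3200 M⁻¹ s⁻¹)
    2 substrate → homo dimer (k5 = 0.18 M⁻¹ s⁻¹)

Target and isomer of the product form a reversible pair on the free catalyst.

The impurity binds catalyst first, with a time constant of 0.488 s, far shorter than the 80 s of a run, so about 0.548 mM of free catalyst remains after that step. The pair then relaxes as a pseudo-first-order step. Forward rate constant times working catalyst, times one plus the reciprocal of the equilibrium constant, inverted, gives 24.8 s: the isomer relaxation time.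

For a single batch, the share of target starts at 100 % and falls with an initial slope of 0.00367 s⁻¹. The curve bends near the relaxation time and runs into the level L = 90.9 %:

share = L + (1 − L)·M, with M the mean of exp(−a/trel) over the ages

This reckoning takes a spread of ages for each set-up, with t the 80 s:

- maple, exponential ages: M = 1/(1 + t/trel) = 0.236, share 93.1 %
- elm, taken as even production: M = (trel/t)(1 − exp(−t/trel)) = 0.297, share 93.6 %
- cedar, roughly a ramp from nothing: M = 2(trel/t) − 2(trel/t)²(1 − exp(−t/trel)) = 0.435, share 94.9 %

Cedar and elm, the top two here, differ by 1.3 percentage points, less than the margin, so this reckoning calls the set-ups equal.

The forecast says none, with cedar 94.2 %, maple 93.3 % and elm 92.7 %, which differs from this reckoning in each percentage and agrees with it in the verdict. Its ground for cedar is that “the slow feed delays target formation, so the isomer lags more”.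

The simulation gives none: cedar 94.2 %, maple 93.3 %, elm 92.6 %.

At 80.0 s, cedar held 76.0 % of its catalyst free, which puts the relaxation time at 27.9 s, shorter than the run. The forecast's verdict would fail with cedar and maple more than 2 points apart; they stand 0.90 points apart. For the neighbour of cedar charged with 1.6 × 10⁻⁴ M of free catalyst, the same reckoning puts the relaxation time at 200 s, longer than the run. The ramp then gives M = 0.879 and a share of 98.9 %, and that flask gave 98.8 %.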